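The runs come from a simulation with constants of no real substance, and the scatter is random.

In a one-step world each second end group finds one first end group and leaves one product, so links plus rings equal the second end groups charged, the limiting reagent.

all flasks: first end groups 20 mM

|  | second end groups | remark | time |
|---|---|---|---|
| Sunday's | 0.95 equiv | the very flask that is asked about, followed so far |  |
| Friday's | 0.64 equiv | run made earlier |  |
| flask | 0.950 equiv |  | 40 h |

- Sunday's (time / h: links / %, rings / %): 2.00: 67, 26; 6.00: 63, 28; 10.0: 67, 32; 15.0: 64, 27
- Friday's (time / h: links / %, rings / %): 2.50: 41, 23; 5.00: 42, 25; 12.0: 41, 23; 30.0: 40, 23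

(each reading ± 1.5 percentage points)

1. how much links the flask holds at 40 h, in percent of the first end groups charged
2. how much rings the flask holds at 40 h, in percent of the first end groups charged
3. how much first end groups the flask holds at 40 h, in percent of the first end groups charged

I test this with a bench rule: average links plus rings over a run and divide by the equivalents charged. Friday's run averages 64.5 % on 0.64 equivalents. Sunday's run, the asked flask followed so far, averages 93.5 % on 0.95. That gives 101 % and 98.4 %. I call this ratio the capture: the share of charged second end groups found in links and rings. Sunday's shortfall of 1.5 percentage points stands against a scatter of 1.1 points on the mean sum.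

The readings show no drift, so I freeze the capture. My reckoning for the asked flask is links 65.2 %, rings 28.3 %, and first end groups 6.50 %, the charge that capture leaves over.

The rule has a border. That remainder lives in the gap between the charges, and the gap measures 24.0 reading scatters on Friday's run but 3.33 in the asked flask. So the remainder is far less sharply read here.

The forecast is links 66 %, rings 28 % and first end groups 6 %, on the ground that the runs are “flat from the first reading onward”. Its links and rings sum to 94.0 %, a little above my 93.5 %.

    first end groups + second end groups → links (k = 0.170 L mol⁻¹ s⁻¹)
    first end groups + second end groups → rings, rate k2*[first end groups] as long as [second end groups] is above zero (k = 4.50 × 10⁻⁴ s⁻¹)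
    first end groups ⇌ dormant form (K = 0.300, k = 9.10 × 10⁻⁶ s⁻¹)
    second end groups → decomposed reagent (k = 5.80 × 10⁻⁵ s⁻¹)

At 40 h the flask holds links 65.6 %, rings 27.0 % and first end groups 5.74 %. Its capture is 97.4 %, which leaves 7.46 % of the charge: those first end groups plus 1.72 % dormant form. The half-life of second end groups by the step to links is 0.093 h at 0.0468 h, far shorter than 3.3 h by decomposition, a ratio of 35.9. The flask ends with 0.491 mM decomposed reagent. The neighbour flask with 0.380 equiv of second end groups has a capture of 98.9 %, and its remainder of 62.4 % stands as 48.1 % first end groups and 14.4 % dormant form.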